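## The problem

Compound 24 is a diterpenoid of the labdane type in the enantiomeric (ent) series. It is a trans-fused decalin. Ring A (C1–C5, C10) carries two hydroxymethyl groups (C18, C19) on C4. Ring B (C5–C10) carries the angular methyl C20 on C10, a formyl group (C17) on C8 and, on C9, the chain C11–C12 that ends in an α-substituted butenolide (C13–C16, C13=C14, carbonyl C16). Four stereocentres must be set (5S, 8S, 9R, 10S): H5 and C20 are anti, C11 is equatorial and on the same face as C20, and the formyl group is equatorial and trans to C11. C8 is epimerisable and its axial epimer would be syn-diaxial to C20, so it can be left to equilibration. C5 can be set alone on a monocyclic precursor and can then direct the quaternary C10. C9 has no acidic hydrogen in any likely intermediate and must come out right when its bond to C10 is made. The α-branched aldehyde, the butenolide (an acceptor for nucleophiles, hydrides, radicals and hydrogen) and the 1,3-diol limit the reagents, so strong base must do its work before the aldehyde and the unsaturated lactone exist. The feature that allows a short route is that C17, C8 and C9 with the whole side chain form an α,β-unsaturated aldehyde. A ring A that offers a C1=C10 alkene (a latent tertiary C10 radical) and an acetaldehyde arm on C5 (C6–C7) can take up this enal at C9–C10 and C7–C8 and close ring B in one operation.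

## Retrosynthesis

**24 from 23 and 21.** No skeletal bond is cut in the last two operations. The diol is carried as the isopropylidene acetal 23, which keeps C4 non-stereogenic. The C13=C14 bond of the butenolide is the last bond formed, by S-oxidation of the saturated α-phenylsulfanyl lactone 21 and sulfoxide elimination. A butenolide present earlier would compete as an acceptor for radicals and hydride. A lactone attached late by enolate alkylation would force protection and release of the C17 aldehyde. The forward steps need sulfide oxidation faster than aldehyde oxidation, elimination into the ring, and an acetal hydrolysis that leaves the aldehyde at its thermodynamic configuration.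

**21 from 19.** The hydrogens at C7 and C8 are removed: 21 is the conjugate-reduction product of the C7=C8 enal 19, with C8 set by equilibration. This accepts the oxidation pattern that an aldol condensation delivers and takes C8 off the list of centres that need kinetic control. Radical deoxygenation of the aldol at C7 would endanger the C–S bond. The forward step needs a 1,4-selective hydride source that tolerates the sulfide and the lactone.

**19 from 9 and 16 (key disconnection).** Ring B is cut at C9–C10 and C7–C8, which releases the ring A aldehyde 9 and the enal 16.
- A polar Michael–aldol sequence is excluded because C10 carries no activating group.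
- A cycloaddition forming the same two bonds would be expected to join the more nucleophilic diene terminus (C7) to the enal β-carbon, the wrong way round, and would leave C5 to a later hydrogenation.
- The radical route needs only the alkene. Carrying the complete masked lactone in 16, and not a protected C12 alcohol, removes protection, deprotection and activation steps after the annulation.
- 9 has one stereocentre and 16 none that survives.
- The forward reaction must transfer a hydrogen atom to the C1=C10 alkene and not to the enal, add anti to the C5 arm, choose the enal face that puts C11 on the side of C20, and close the aldol before the enolate is protonated.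

**16 from 14 and 15; 14 from 11 and 12; 11 from 10.** C8=C9 is cut by Wittig olefination of aldehyde 14 with ylide 15. C12–C13 is cut by alkylation of the enolate of sulfide 11 with bromo acetal 12. Sulfide 11 comes from bromo lactone 10 and a thiolate. The only strongly basic step of the side chain is thus done on a small molecule without other functionality, three steps from catalogue compounds.

**9 from 6 and 7.** The C5–C6 bond is cut by a Claisen rearrangement of the allyl vinyl ether 8, made from allylic alcohol 6 and vinyl ether 7. One operation transfers chirality from the C1 carbinol to C5, moves the alkene to C1=C10 and delivers C7 as the aldehyde. The neighbouring cut is conjugate addition of a vinyl metal to enone 5 with enolate trapping as the triflate, triflate reduction, hydroboration and oxidation. It would take four to five steps and would need an enantioselective cuprate addition at a β-carbon flanked by a quaternary centre on an α-methyl enone. The rearrangement must form a bond next to C4 suprafacially.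

**6 from 5; 5 from 2 and 3; 2 from 1.** The carbinol of 6 comes from CBS reduction of enone 5. Enone 5 is cut at C3–C4 (Michael addition) and C5=C10 (aldol condensation), a Robinson annulation of the α-branched aldehyde 2 with vinyl ketone 3. The α-carbon of 2 becomes the spiro centre C4, which a ketone partner could not provide. 2 is the oxidation product of alcohol 1. Enone 5 is achiral, so ring A needs no stereocontrol up to this point.

## Roads not taken

Alternative 1: Both rings would be closed at once by cutting C4–C5 and C9–C10 of the acyclic (E,E)-epoxy diene A1, in which C3–C4 is a spiro epoxide on the dioxane.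
- Forward step: Cp2TiCl (trivalent titanium, formed in the flask from Cp2TiCl2 and manganese) opens the epoxide at its more substituted carbon. The C4 radical adds to C5, the C10 radical adds to C9, and the C8 radical is lost as the exocyclic C8=C17 alkene, giving the bicyclic alcohol A2.
- Merits: two rings, the quaternary C10 and the relative configuration of C5, C9 and C10 come from one chair–chair transition state. In the control of C9 this road is better than the chosen one, where C9 rests on the facial preference of an open-chain enal.
- Weak points for 24: A2 carries a C3 hydroxyl that must be removed. C17 arrives as a methylene that needs hydroboration, oxidation and epimerisation. The silyl ether must still be turned into the butenolide with the aldehyde protected. A1 needs a multistep polyene assembly and an enantioselective epoxidation of an alkene flanked by two allylic oxygens.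
- Comparison: the chosen plan sets against the better C9 control of A2 that its key step delivers C17 as the aldehyde, no surplus oxygen and the lactone in place. Three steps remain after the annulation, where this road would need about ten.

Alternative 2: Ring A would be closed last at C1–C10 on a ring B that already holds C5, C8 and C9.
- Forward step: the diazo ketone A3 (C2 carbonyl, C1 diazo carbon, tethered to C5 through C3 and C4, with an exocyclic C10=C20 methylene) is decomposed by Cu(acac)2 (divalent copper). The carbenoid adds across C10=C20 to give the cyclopropyl ketone A4. Li/NH3 then cleaves C1–C20, the cyclopropane bond that overlaps best with the carbonyl, and leaves C20 as the angular methyl.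
- Merits: the quaternary centre is made by an intramolecular addition tied to C5, so C10 is as secure as a centre can be. In this respect the road is better than an intermolecular addition of a tertiary radical to a β-substituted enal.
- Weak points: the hard part of 24, three contiguous centres (C5, C8, C9) on a cyclohexane, has to be solved before the key step. The C2 ketone must then be removed, the dissolving metal also cleaves the benzyl ether, and the diazo ketone lengthens a linear sequence.
- Comparison: the chosen route buys brevity with less certainty at C10 and C9. It sets against the security of A4 that ring B and its three substituents form together from a precursor with one stereocentre.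

Alternative 3: Ring A would be annulated onto a ring B enone by cutting C4–C5, C1–C10 and C3–C4.
- Forward step: a chiral oxazaborolidinium Lewis acid catalyses the Mukaiyama–Michael addition of the malonate silyl ketene acetal A6 to C5 of 2-methylcyclohex-2-enone A5. The silyl enol ether is converted with MeLi into the lithium enolate, which is alkylated at C10 by the iodide end of 1-chloro-3-iodopropane A7. The malonate anion closes ring A by displacing chloride, giving the decalone A8.
- Merits: catalytic enantiocontrol from three achiral catalogue compounds, a trans fusion from alkylation anti to the C5 substituent, and a geminal diester that maps onto the two hydroxymethyl groups. In speed of access to an enantioenriched decalin with C4, C5 and C10 correct, this road is better than the chosen one, which needs four steps to reach 9.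
- Weak points: A8 has only a ketone at C9. C8 with its formyl group, C9 with its chain and both stereocentres must still be built on a carbonyl flanked by the quaternary C10, where addition and olefination are slow. The diester must be reduced and protected meanwhile.
- Comparison: the chosen plan pays with a less secure ring fusion, but it brings in C17, C8, C9 and the complete side chain in the ring-forming step, which the many steps after A8 cannot match.

Key step: step 8

Remark: labdane numbering is used for every intermediate, including the monocyclic ones.
Remark: compounds 11, 13, 14 and 16 to 22 contain the sulfur-bearing lactone carbon C13 in both configurations; step 10 makes it sp2, so it is left undefined.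
Remark: the (R)-CBS catalyst is assumed to give (9S)-6 by the usual model (alkenyl arm as the large group); if the assignment of 6 proves opposite, the enantiomeric catalyst is used.

## Route

Step 1
Reactants: 1 (2,2-dimethyl-1,3-dioxan-5-yl)methanol
Product: 2 2,2-dimethyl-1,3-dioxane-5-carbaldehyde
Conditions: 2,2,6,6-tetramethylpiperidin-1-oxyl (TEMPO, cat.), PhI(OAc)2, CH2Cl2, rt
Reagents that add atoms: none
Why: Nitroxyl-catalysed (oxoammonium) oxidation of a primary alcohol stops at the aldehyde under conditions that are neither strongly acidic nor basic, which suits the acetonide and the enolisable β-alkoxy aldehyde; 2 is used without storage.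

Step 2
Reactants: 2 2,2-dimethyl-1,3-dioxane-5-carbaldehyde; 3 pent-1-en-3-one
Product: 5 3,3,8-trimethyl-2,4-dioxaspiro[5.5]undec-7-en-9-one, via keto aldehyde 4 (not isolated)
Conditions: Et2NSiMe3 (20 mol%), MeCN, 80 °C; then aq. KOH, Bu4NOH (cat.), THF–Et2O, 40 °C
Reagents that add atoms: none
Why: Robinson annulation: amine-catalysed (enamine) Michael addition of the α-branched aldehyde to the vinyl ketone creates the quaternary C4, and hydroxide then closes C5=C10 by aldol condensation of the ethyl ketone onto the non-enolisable aldehyde of 4. The dioxane ring holds its C–O bonds away from ideal overlap with the enamine π system, which should slow β-elimination.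

Step 3
Reactants: 5 3,3,8-trimethyl-2,4-dioxaspiro[5.5]undec-7-en-9-one
Product: 6 (9S)-3,3,8-trimethyl-2,4-dioxaspiro[5.5]undec-7-en-9-ol
Conditions: (R)-1-methyl-3,3-diphenyltetrahydro-1H,3H-pyrrolo[1,2-c][1,3,2]oxazaborole ((R)-Me-CBS, 15 mol%), BH3·SMe2, THF, −20 °C; MeOH
Reagents that add atoms: none
Why: CBS reduction, a 1,2-reduction of an α-substituted cyclic enone by oxazaborolidine-activated borane. The 2-methylalkenyl arm acts as the large group, so the (R)-catalyst should give the (S)-carbinol, which becomes the source of the C5 configuration.

Step 4
Reactants: 6 (9S)-3,3,8-trimethyl-2,4-dioxaspiro[5.5]undec-7-en-9-ol; 7 butyl vinyl ether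
Product: 9 2-[(7S)-3,3,8-trimethyl-2,4-dioxaspiro[5.5]undec-8-en-7-yl]acetaldehyde, via allyl vinyl ether 8 (not isolated)
Conditions: Pd(OCOCF3)2 (divalent palladium, 2 mol%), 4,7-diphenyl-1,10-phenanthroline, Et3N (cat.), neat 7, 75 °C; then xylenes, 180 °C, sealed tube
Reagents that add atoms: none
Why: Palladium-catalysed transfer vinylation followed by Claisen rearrangement. The [3,3] shift is suprafacial across the ring allyl unit, so C6 is delivered to C5 on the face that carried the C1 oxygen; this gives (S)-C5, moves the alkene to C1=C10 and releases C7 as the aldehyde.

Step 5
Reactants: 10 3-bromooxolan-2-one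
Product: 11 3-(phenylsulfanyl)oxolan-2-one
Conditions: PhSH, Et3N, CH2Cl2, 0 °C to rt
Reagents that add atoms: thiophenol, Sc1ccccc1
Why: SN2 displacement of an α-bromo lactone by thiophenolate under mild amine base, a standard entry to α-arylsulfanyl lactones.

Step 6
Reactants: 11 3-(phenylsulfanyl)oxolan-2-one; 12 3-bromo-1,1-dimethoxypropane
Product: 14 3-[2-oxo-3-(phenylsulfanyl)oxolan-3-yl]propanal, via dimethyl acetal 13 (not isolated)
Conditions: LiN(i-Pr)2, THF, −78 °C; 12, NaI (cat.), DMPU, −78 °C to rt; then 1 M HCl, THF, rt
Reagents that add atoms: water, O
Why: Alkylation of the sulfur-stabilised lactone enolate with a primary halide builds the quaternary C13 and the C12–C13 bond, and the dimethyl acetal is cleaved by the acidic work-up. All enolate chemistry of the side chain is finished before any decalin aldehyde exists.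

Step 7
Reactants: 14 3-[2-oxo-3-(phenylsulfanyl)oxolan-3-yl]propanal; 15 (triphenylphosphoranylidene)acetaldehyde
Product: 16 (2E)-5-[2-oxo-3-(phenylsulfanyl)oxolan-3-yl]pent-2-enal
Conditions: PhMe, 80 °C
Reagents that add atoms: none
Why: Wittig olefination with a stabilised formyl ylide gives the (E)-enal (C17, C8, C9); a slight deficit of ylide limits a second homologation to the dienal.

Step 8
Reactants: 9 2-[(7S)-3,3,8-trimethyl-2,4-dioxaspiro[5.5]undec-8-en-7-yl]acetaldehyde; 16 (2E)-5-[2-oxo-3-(phenylsulfanyl)oxolan-3-yl]pent-2-enal
Product: 19 ring B enal (18,19-O-isopropylidene-17-oxo-13-(phenylsulfanyl)labd-7-en-16,15-olide skeleton; H5 anti to C20; C11 on the face of C20), via aldol 17 (not isolated), via mesylate 18 (not isolated)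
Conditions: Fe(acac)3 (trivalent iron, 30 mol%), PhSiH3 (added slowly), EtOH–(CH2OH)2 5:1, 0 °C to rt, 16 in excess; then MsCl, Et3N, CH2Cl2, 0 °C to rt
Reagents that add atoms: none
Why: An iron hydride formed from Fe(acac)3 and PhSiH3 transfers a hydrogen atom to C1 of the electron-rich trisubstituted alkene of 9; the tertiary C10 radical adds to the β-carbon (C9) of 16 (Giese addition), the α-formyl radical is reduced by divalent iron to the enolate (radical–polar crossover), and C8 adds to the tethered C7 aldehyde to give aldol 17, which is mesylated to 18 and loses methanesulfonate by E1cB to give 19. The closest known reaction type is the iron-hydride-initiated conjugate addition and aldol annulation of γ,δ-unsaturated aldehydes with enals and enones to decalins. Ring B closes by 6-exo-trig aldol addition of the C8 enolate to the C7 carbonyl. C10 is controlled by C5: the radical is attacked on the face opposite the equatorial acetaldehyde arm, so C9 and C6 end trans-diequatorial on ring A, the methyl axial, and the fusion trans. C9 is controlled by the shape of ring A around the forming bond: only H9 can sit beneath the ring between C1 and C5, the sp3 chain carbon C11 takes the open sector between C1 and C20, and the flat alkene carbon C8, tilted away by the obtuse attack angle, takes the sector beside C6 where the aldol needs it; this puts C11 equatorial and on the face of C20. The C7 and C8 centres of 17 are erased by the dehydration, and both C13 epimers behave alike. The step needs hydrogen-atom transfer to the donor alkene in preference to reduction of the enal or the aldehydes; the electron-rich alkene, slow addition of silane and an excess of 16 secure this, and the sulfide, lactone and acetonide are inert.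

Step 9
Reactants: 19 ring B enal
Product: 21 saturated aldehyde with equatorial formyl group at C8 (18,19-O-isopropylidene-17-oxo-13-(phenylsulfanyl)labdan-16,15-olide skeleton; C5/C8/C9/C10 as in 24), via C8-epimeric aldehyde 20 (not isolated)
Conditions: [(Ph3P)CuH]6 (monovalent copper), THF–H2O, rt; then DBU, CH2Cl2, rt
Reagents that add atoms: none
Why: Conjugate reduction by the hexameric copper hydride delivers hydride to C7 and spares the saturated lactone, the sulfide and the acetonide; hydrolysis of the copper enolate gives 20. DBU then equilibrates C8 to the equatorial aldehyde, because the axial formyl group would be syn-diaxial to C20, so C8 is set under thermodynamic control.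

Step 10
Reactants: 21 saturated aldehyde with equatorial formyl group at C8
Product: 23 18,19-O-isopropylidene acetal of 24, via sulfoxide 22 (not isolated)
Conditions: 3-chloroperbenzoic acid (1.0 equiv), CH2Cl2, −78 °C; then PhMe, 110 °C
Reagents that add atoms: none
Why: Sulfide oxidation at −78 °C is much faster than peracid attack on the aldehyde. Thermal syn-elimination of the sulfoxide (dehydrosulfenylation) takes the ring hydrogen at C14 and gives the endocyclic butenolide, both C13 epimers converging on one product.

Step 11
Reactants: 23 18,19-O-isopropylidene acetal of 24
Product: 24 (5S,8S,9R,10S)-18,19-dihydroxy-17-oxolabd-13-en-16,15-olide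
Conditions: AcOH–H2O–THF 3:1:1, 40 °C
Reagents that add atoms: none
Why: Acid hydrolysis of the isopropylidene acetal. The butenolide tolerates aqueous acetic acid, the aldehyde already has its thermodynamic configuration, and the diol cannot reach C17.

## Compound list

1 | (2,2-dimethyl-1,3-dioxan-5-yl)methanol | OCC1COC(C)(C)OC1 | starting material
2 | 2,2-dimethyl-1,3-dioxane-5-carbaldehyde | O=CC1COC(C)(C)OC1 | intermediate
3 | pent-1-en-3-one | CCC(=O)C=C | starting material
4 | 2,2-dimethyl-5-(3-oxopentyl)-1,3-dioxane-5-carbaldehyde | CCC(=O)CCC1(C=O)COC(C)(C)OC1 | intermediate
5 | 3,3,8-trimethyl-2,4-dioxaspiro[5.5]undec-7-en-9-one | CC1=CC2(COC(C)(C)OC2)CCC1=O | intermediate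
6 | (9S)-3,3,8-trimethyl-2,4-dioxaspiro[5.5]undec-7-en-9-ol | CC1=CC2(COC(C)(C)OC2)CC[C@@H]1O | intermediate
7 | butyl vinyl ether (1-(ethenyloxy)butane) | C=COCCCC | starting material
8 | (9S)-9-(ethenyloxy)-3,3,8-trimethyl-2,4-dioxaspiro[5.5]undec-7-ene | CC1=CC2(COC(C)(C)OC2)CC[C@@H]1OC=C | intermediate
9 | 2-[(7S)-3,3,8-trimethyl-2,4-dioxaspiro[5.5]undec-8-en-7-yl]acetaldehyde | CC1=CCCC2(COC(C)(C)OC2)[C@H]1CC=O | intermediate
10 | 3-bromooxolan-2-one (α-bromo-γ-butyrolactone, racemic) | O=C1OCCC1Br | starting material
11 | 3-(phenylsulfanyl)oxolan-2-one (racemic) | O=C1OCCC1Sc1ccccc1 | intermediate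
12 | 3-bromo-1,1-dimethoxypropane | COC(CCBr)OC | starting material
13 | 3-(3,3-dimethoxypropyl)-3-(phenylsulfanyl)oxolan-2-one (racemic) | COC(CCC1(Sc2ccccc2)CCOC1=O)OC | intermediate
14 | 3-[2-oxo-3-(phenylsulfanyl)oxolan-3-yl]propanal (racemic) | O=CCCC1(Sc2ccccc2)CCOC1=O | intermediate
15 | (triphenylphosphoranylidene)acetaldehyde | O=CC=P(c1ccccc1)(c1ccccc1)c1ccccc1 | starting material
16 | (2E)-5-[2-oxo-3-(phenylsulfanyl)oxolan-3-yl]pent-2-enal (racemic) | O=C/C=C/CCC1(Sc2ccccc2)CCOC1=O | intermediate
17 | aldol adduct: trans-decalin with 7-hydroxy and 8-formyl groups, C4 spiro-acetonide, C9 chain CH2CH2 to the 3-(phenylsulfanyl)oxolan-2-one; C5, C9, C10 as in 24; mixture at C7, C8 and C13 | C[C@@]12CCCC3(COC(C)(C)OC3)[C@H]1CC(O)C(C=O)[C@H]2CCC4(Sc5ccccc5)CCOC4=O | intermediate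
18 | 7-O-methanesulfonate of 17 | C[C@@]12CCCC3(COC(C)(C)OC3)[C@H]1CC(OS(C)(=O)=O)C(C=O)[C@H]2CCC4(Sc5ccccc5)CCOC4=O | intermediate
19 | ring B enal: 18,19-O-isopropylidene-17-oxo-13-(phenylsulfanyl)labd-7-en-16,15-olide skeleton; H5 anti to C20, C11 on the face of C20; both C13 epimers | C[C@@]12CCCC3(COC(C)(C)OC3)[C@H]1CC=C(C=O)[C@H]2CCC4(Sc5ccccc5)CCOC4=O | intermediate
20 | 7,8-dihydro derivative of 19 as a mixture of C8 epimers | C[C@@]12CCCC3(COC(C)(C)OC3)[C@H]1CCC(C=O)[C@H]2CCC4(Sc5ccccc5)CCOC4=O | intermediate
21 | 7,8-dihydro derivative of 19 with equatorial C8 formyl group (trans to C11); C5, C8, C9, C10 as in 24; both C13 epimers | C[C@@]12CCCC3(COC(C)(C)OC3)[C@H]1CC[C@H](C=O)[C@H]2CCC4(Sc5ccccc5)CCOC4=O | intermediate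
22 | S-oxide (sulfoxide) of 21 | C[C@@]12CCCC3(COC(C)(C)OC3)[C@H]1CC[C@H](C=O)[C@H]2CCC4(S(=O)c5ccccc5)CCOC4=O | intermediate
23 | 18,19-O-isopropylidene acetal of 24 | C[C@@]12CCCC3(COC(C)(C)OC3)[C@H]1CC[C@H](C=O)[C@H]2CCC4=CCOC4=O | intermediate
24 | (5S,8S,9R,10S)-18,19-dihydroxy-17-oxolabd-13-en-16,15-olide (CNP0332660.1) | C[C@@]12CCCC(CO)(CO)[C@H]1CC[C@H](C=O)[C@H]2CCC1=CCOC1=O | target

## Step count and risks

Total step count: 11. Longest linear sequence: 8 steps (steps 1, 2, 3, 4, 8, 9, 10, 11).

**Step 8 (key step).** The facial choice at the enal β-carbon is made in an open transition state, so C9 may form as a mixture. A tertiary radical also adds slowly to a β-substituted acceptor, so reduction of the C10 radical or hydrogen-atom-transfer reduction of the enal can compete. The fallback moves the C9–C10 bond formation into a ring closure; it sets out from 9 and comes back at 23. Reduction of 9 with NaBH4 gives 2-[(7S)-3,3,8-trimethyl-2,4-dioxaspiro[5.5]undec-8-en-7-yl]ethanol F1, and iodination (I2, PPh3, imidazole) gives the iodide F2. Alkylation of the sodium salt of dimethyl glutaconate with F2 gives the pentenedioate F3, in which C8 carries a methyl ester (C17) and C9=C11 is an enoate. Fe(acac)3 and PhSiH3 generate the same C10 radical, which closes ring B by 6-exo-trig addition to C9 through a chair-like transition state with the acrylate arm equatorial, giving the decalin diester F4. LiAlH4 gives the diol F5, and Swern oxidation followed by DBU gives the dialdehyde F6 with the C8 formyl group equatorial. The unhindered C12 aldehyde alone reacts with 3-(triphenylphosphoranylidene)oxolan-2-one to give the (E)-alkylidene lactone F7. RhCl3·3H2O (trivalent rhodium) in ethanol moves the double bond into the lactone ring to give 23. This costs eight operations in place of three and the ring fusion still rests on the cyclisation, but C9 no longer depends on an intermolecular approach.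

**Step 2.** The enamine or enolate of 2 can expel a ring oxygen from the β-position, and the opened hemiketal then loses acetone; this β-elimination competes with the slow Michael addition of an α-branched aldehyde. The fallback is a kinetic metalloenamine alkylation at low temperature; it sets out from 2 and 3 and comes back at 4. HBr and ethane-1,2-diol convert 3 into 2-(2-bromoethyl)-2-ethyl-1,3-dioxolane F8. Cyclohexylamine and 2 give the imine F9. Deprotonation of F9 with LiN(i-Pr)2 at −78 °C, alkylation with F8 (NaI) and buffered hydrolysis of the imine give the ketal aldehyde F10. Acetal exchange with pyridinium tosylate in wet acetone frees the ketone as 4, while the solvent holds the acetonide in place; KOH then closes 5 as in step 2.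

**Step 4.** Vinyl transfer to the hindered secondary allylic alcohol may stall, or the rearrangement, which forms a bond next to the quaternary C4, may need temperatures at which the allyl vinyl ether ionises and eliminates to a diene. The fallback is the Eschenmoser–Claisen rearrangement, which forms a ketene N,O-acetal directly on the alcohol and rearranges at lower temperature; it sets out from 6 and comes back at 9. Heating 6 with N,N-dimethylacetamide dimethyl acetal in xylene at 140 °C gives the dimethylamide F11 with the same suprafacial transfer of chirality. Cp2Zr(H)Cl (tetravalent zirconium) reduces the tertiary amide to aldehyde 9.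

**Step 9.** Hydride delivery to the α-branched enal may be slow, so that 1,2-reduction of the aldehyde or copper-mediated cleavage of the C–S bond next to the lactone carbonyl competes. The fallback is a radical conjugate reduction; it sets out from 19, comes back at 21 and passes through no compound outside the list (entry F0). Mn(dpm)3 (dpm = dipivaloylmethanate, trivalent manganese) and PhSiH3 in i-PrOH transfer a hydrogen atom to C7, and the C8 radical is reduced to the enolate and protonated. DBU then equilibrates C8 as before.

## Further compounds

F1 | step 8 | 2-[(7S)-3,3,8-trimethyl-2,4-dioxaspiro[5.5]undec-8-en-7-yl]ethanol | CC1=CCCC2(COC(C)(C)OC2)[C@H]1CCO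
F2 | step 8 | (7S)-7-(2-iodoethyl)-3,3,8-trimethyl-2,4-dioxaspiro[5.5]undec-8-ene | CC1=CCCC2(COC(C)(C)OC2)[C@H]1CCI
F3 | step 8 | dimethyl (2E)-4-{2-[(7S)-3,3,8-trimethyl-2,4-dioxaspiro[5.5]undec-8-en-7-yl]ethyl}pent-2-enedioate (both C4 epimers) | CC1=CCCC2(COC(C)(C)OC2)[C@H]1CCC(C(=O)OC)/C=C/C(=O)OC
F4 | step 8 | trans-decalin diester: methyl ester at C8, CH2CO2Me at C9, C4 spiro-acetonide; C5, C9, C10 as in 24; mixture at C8 | C[C@@]12CCCC3(COC(C)(C)OC3)[C@H]1CCC(C(=O)OC)[C@H]2CC(=O)OC
F5 | step 8 | diol from F4: CH2OH at C8, CH2CH2OH at C9 | C[C@@]12CCCC3(COC(C)(C)OC3)[C@H]1CCC(CO)[C@H]2CCO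
F6 | step 8 | dialdehyde: equatorial CHO at C8, CH2CHO at C9; C5, C8, C9, C10 as in 24 | C[C@@]12CCCC3(COC(C)(C)OC3)[C@H]1CC[C@H](C=O)[C@H]2CC=O
F7 | step 8 | (E)-12(13)-alkylidene lactone isomer of 23 | C[C@@]12CCCC3(COC(C)(C)OC3)[C@H]1CC[C@H](C=O)[C@H]2C/C=C4\CCOC4=O
F8 | step 2 | 2-(2-bromoethyl)-2-ethyl-1,3-dioxolane | CCC1(CCBr)OCCO1
F9 | step 2 | N-cyclohexyl-1-(2,2-dimethyl-1,3-dioxan-5-yl)methanimine | CC1(C)OCC(C=NC2CCCCC2)CO1
F10 | step 2 | 5-[2-(2-ethyl-1,3-dioxolan-2-yl)ethyl]-2,2-dimethyl-1,3-dioxane-5-carbaldehyde | CCC1(CCC2(C=O)COC(C)(C)OC2)OCCO1
F11 | step 4 | N,N-dimethyl-2-[(7S)-3,3,8-trimethyl-2,4-dioxaspiro[5.5]undec-8-en-7-yl]acetamide | CC1=CCCC2(COC(C)(C)OC2)[C@H]1CC(=O)N(C)C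
F0 | step 9 | none | none
A1 | alternative 1 | (E,E)-epoxy diene with spiro epoxide on the dioxane and silyl ether terminus | CC(C)(C)[Si](C)(C)OCC/C=C(C)/CC/C=C(C)/CC[C@H]1OC12COC(C)(C)OC2
A2 | alternative 1 | 3-hydroxy-8(17)-ene trans-decalin with C4 spiro-acetonide and C12 silyl ether | C[C@@]12CC[C@H](C3(COC(C)(C)OC3)[C@H]1CCC(=C)[C@H]2CCO[Si](C)(C)C(C)(C)C)O
A3 | alternative 2 | diazomethyl ketone on ring B with exocyclic C10=C20 methylene | [N-]=[N+]=CC(=O)CC1(COC(C)(C)OC1)[C@H]1CC[C@H](CO[Si](C)(C)C(C)(C)C)[C@@H](CCOCc2ccccc2)C1=C
A4 | alternative 2 | tricyclic cyclopropyl ketone (C2 ketone, C1–C10–C20 cyclopropane) | C1[C@@]23[C@@H]1C(=O)CC4(COC(C)(C)OC4)[C@H]2CC[C@H](CO[Si](C)(C)C(C)(C)C)[C@H]3CCOCc1ccccc1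
A5 | alternative 3 | 2-methylcyclohex-2-en-1-one | CC1=CCCCC1=O
A6 | alternative 3 | methyl 3-methoxy-3-[(trimethylsilyl)oxy]prop-2-enoate | COC(=O)C=C(OC)O[Si](C)(C)C
A7 | alternative 3 | 1-chloro-3-iodopropane | ClCCCI
A8 | alternative 3 | trans-decalin C9 ketone with C4 geminal dimethyl ester | C[C@@]12CCCC(C(=O)OC)(C(=O)OC)[C@H]1CCCC2=O
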